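The data were generated by integration from invented constants; noise was put on by code.

**The vessel.** A closed, stirred vessel at constant temperature holds substrate, partner and capture agent, and the suspected steps lead from them to target.

| flask | substrate | partner | capture agent | temperature | remark | time |
|---|---|---|---|---|---|---|
| green | 15 mM | 0.70 equiv | 0.75 mM | 20 °C | the very flask that is asked about, followed so far |  |
| ochre | 30 mM | 0.70 equiv | 0.75 mM | 15 °C | run made earlier |  |
| flask | 15 mM | 0.700 equiv | 0.750 mM | 20 °C |  | 3.0 h |

| run | time / min | target / % | substrate / % |
|---|---|---|---|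
| green | 20.0 | 9.0 | 55.0 |
| green | 40.0 | 11.7 | 55.9 |
| green | 60.0 | 13.8 | 57.2 |
| green | 80.0 | 14.2 | 58.6 |
| green | 90.0 | 14.1 | 58.2 |
| green | 120 | 15.8 | 60.3 |
| green | 150 | 17.0 | 60.2 |
| ochre | 0.833 | 0 | 60.8 |
| ochre | 1.33 | 0.1 | 58.6 |
| ochre | 2.00 | 0 | 58.0 |
| ochre | 3.00 | 0.1 | 55.3 |
| ochre | 4.00 | 1.4 | 54.8 |
| ochre | 6.00 | 1.7 | 53.7 |
| ochre | 10.0 | 2.5 | 51.2 |

(readings scatter by 0.5 percentage points)

- noon: at 3.0 h raise the temperature by 10 K, then wait 3.0 h
- dusk: change nothing and wait 3.0 h more
- autumn: at 3.0 h add partner, 50.0 % of the amount charged, then wait 3.0 h
- midnight: at 3.0 h take out 90 % of the target then present, then wait 3.0 h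

- what is taken out of target is counted as made
- on the list of suspects stand: partner + intermediate B -> intermediate C; intermediate C <-> target; capture agent + intermediate B -> trapped intermediate; substrate + partner <-> intermediate A; intermediate A <-> intermediate B
- additions bring no volume worth counting

- target, in percent of the substrate first charged, at 3.0 h
- the option that brings most further target ("none" if no option brings more than 2 percentage points) (noon / dusk / autumn / midnight / none)
- target present, with what was taken out counted in, in percent of the substrate first charged, after dusk
- target present, with what was taken out counted in, in percent of the substrate first charged, after midnight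

**Counting partner.** Each substrate that leaves its free form takes one partner, and the step to intermediate C takes a second, while target comes from intermediate C without any more. Trapped intermediate holds one partner per substrate. I let all the capture agent end there, a share s = 5.00 % of the substrate. With e the equivalents of partner, I folded the charges into one number, the ceiling F = (e − s)/2 = 32.5 %, the largest share of the substrate that can stand as intermediate C plus target once the capture agent is spent so, with partner as limiting reagent for that pair.

**The correction.** Call that pair W. Subtracting the substrate balance from the partner balance leaves W = e − (substrate gone) − free partner. I neglected free partner, taking it as the small term. The green reading of 60.2 % substrate at 150 min then gives W = 30.2 %, which is 2.3 percentage points under F. Target read 17.0 %, so its share of the pair read f = 0.563.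

**Reading off.** One number was not enough: F bounds the pair, and f must split it. I held f steady, so target ends near fF = 18.3 %. For 3.0 h I took the midpoint of that and the last reading, 17.6 %. Dusk I put near 18.3 %. Autumn lifts F to 50.0 %, which I reckoned to gain 10 points. Midnight lets the pair split afresh, which I reckoned to gain 6.9 points and to make 24.5 %. Noon leaves F as it stands, so I chose autumn, whose reckoned gain is more than that of midnight.

The forecast gave 18.2 %, 22.2 % after dusk and 23.5 % after midnight, and chose autumn (“Autumn is clearly best”), and its dusk stood above mine.

    partner + intermediate B → intermediate C (k = 0.243 M⁻¹ s⁻¹, Ea = 43.0 kJ mol⁻¹)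
    intermediate C ⇌ target (K = 1.40, k = 0.00430 s⁻¹, Ea = 92.0 kJ mol⁻¹, ΔH = −13.0 kJ mol⁻¹)
    capture agent + intermediate B → trapped intermediate (k = 0.805 M⁻¹ s⁻¹, Ea = 49.0 kJ mol⁻¹)
    substrate + partner ⇌ intermediate A (K = 66.0 M⁻¹, k = 2.60 M⁻¹ s⁻¹, Ea = 41.0 kJ mol⁻¹, ΔH = −11.0 kJ mol⁻¹)
    intermediate A ⇌ intermediate B (K = 4.48, k = 0.00594 s⁻¹, Ea = 94.0 kJ mol⁻¹, ΔH = −25.0 kJ mol⁻¹)
    (constants at 20 °C)

**The result.** The flask gave 16.7 % at 3.0 h, 17.8 % after dusk and 24.0 % after midnight, and autumn brought the most, 11 points. Intermediate C and target relax by their own step alone, both ways together, with a half-life of 1.57 min, short against 3.0 h. In this flask the pair stood at 32.1 % after 1800 min, under F. The flask with 1.80 equiv of partner has a ceiling of 87.5 %, and its pair stood at 84.0 % after 180 min.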